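**Strategy.** Everything rests on cutting the C15–C16 bond of ring D. An intramolecular Nozaki–Hiyama–Kishi reaction joins the C16 alkenyl iodide on C13 to the C15 aldehyde on C8. In one operation it delivers the five-membered ring D of the bicyclo[3.2.1]octane, the C16=C17 methylene and the C15 oxygen. It exploits the 1,3-cis disposition of the C8 and C13 substituents on cyclohexane ring C, which lets both turn axial and bridge. The precursor is the ring A / spiro-δ-lactone / ring C tricycle with the C8 formyl group, the C13 1-iodovinyl group, acetates on O1 and O19 and a silyl ether on O6. Its stereocentres come from a Robinson annulation, a radical spirolactonisation, a Diels–Alder reaction and an equilibration.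

Key step: step 23

Remark: atoms carry ent-kaurane numbers; ring A = C1–C5/C10, δ-lactone = C7(=O)–O–C20–C10–C9–C8, ring C = C8/C9/C11–C14, ring D = C8/C14/C13/C16/C15.
Remark: O6 is carried as a tert-butyldiphenylsilyl ether, which survives the selective fluoride step 12 and the acid step 21 better than a tert-butyldimethylsilyl ether; the skeletons of precursor 36 and product 37 are unchanged.
Remark: the ligand antipodes in steps 3 and 5 are those that give the drawn enantiomer; (R) is proposed for both and must be confirmed on first use.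

Step 1
Reactants: 1 methyl 2-hydroxyacetate
Product: 2 methyl 2-[(tert-butyldiphenylsilyl)oxy]acetate
Conditions: t-BuPh2SiCl, imidazole, DMF, 0 °C → rt
Reagents that add atoms: tert-butyl(chloro)diphenylsilane, CC(C)(C)[Si](Cl)(c1ccccc1)c1ccccc1
Why: Imidazole-promoted silylation of a primary alcohol (silyl ether formation); no stereocentre is involved.

Step 2
Reactants: 2 methyl 2-[(tert-butyldiphenylsilyl)oxy]acetate; 3 tert-butyl propanoate
Product: 4 tert-butyl 4-[(tert-butyldiphenylsilyl)oxy]-2-methyl-3-oxobutanoate (racemic)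
Conditions: LiN(i-Pr)2 (2.2 equiv), 3 (2.2 equiv), THF, −78 °C; then 2, −78 → −20 °C; AcOH
Reagents that add atoms: none
Why: Crossed Claisen condensation: the lithium enolate of the slowly self-condensing tert-butyl ester is acylated by the more electrophilic α-silyloxy methyl ester, and the second equivalent of enolate deprotonates the β-keto ester and drives the reaction.

Step 3
Reactants: 4 tert-butyl 4-[(tert-butyldiphenylsilyl)oxy]-2-methyl-3-oxobutanoate; 5 but-3-en-2-one
Product: 6 tert-butyl (2R)-2-{[(tert-butyldiphenylsilyl)oxy]acetyl}-2-methyl-5-oxohexanoate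
Conditions: [Pd((R)-binap)(H2O)2](OTf)2 (5 mol %), THF, −20 °C
Reagents that add atoms: none
Why: Catalytic enantioselective Michael addition: the β-keto ester binds the chiral diphosphine–palladium cation as an O,O-chelated enolate with one face screened by a P-aryl group, so the enone is attacked from the open face and the quaternary C4 is formed as the (R) centre.

Step 4
Reactants: 6 tert-butyl (2R)-2-{[(tert-butyldiphenylsilyl)oxy]acetyl}-2-methyl-5-oxohexanoate
Product: 7 tert-butyl (1R)-2-{[(tert-butyldiphenylsilyl)oxy]methyl}-1-methyl-4-oxocyclohex-2-ene-1-carboxylate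
Conditions: pyrrolidine (0.3 equiv), AcOH (0.3 equiv), toluene, 60 °C
Reagents that add atoms: none
Why: Second half of a Robinson annulation: the pyrrolidine enamine of the unhindered methyl ketone (C10) attacks the activated α-silyloxy ketone C5 and loss of water gives the cyclohexenone without touching C4.

Step 5
Reactants: 7 tert-butyl (1R)-2-{[(tert-butyldiphenylsilyl)oxy]methyl}-1-methyl-4-oxocyclohex-2-ene-1-carboxylate; 8 N,N-dimethylmethyleneiminium iodide
Product: 10 C10 dimethylaminomethyl ketone (Mannich base; C6 arm cis to the C19 ester), via silyl enol ether 9 (not isolated)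
Conditions: Cu(OAc)2·H2O (5 mol %), (R)-DTBM-SEGPHOS (5.5 mol %), (EtO)2MeSiH, toluene, 0 °C → rt; then 8, CH2Cl2, rt; aq. NaHCO3
Reagents that add atoms: none
Why: Copper hydride conjugate reduction (1,4-hydrosilylation) followed by a Mannich reaction of the regiodefined silyl enol ether: hydride enters C5 anti to the pseudo-axial C4 ester, an approach the matched ligand reinforces, so C6 ends cis to C19, while the C10 centre of the Mannich base is of no consequence.

Step 6
Reactants: 10 C10 dimethylaminomethyl ketone
Product: 12 tert-butyl 2-{[(tert-butyldiphenylsilyl)oxy]methyl}-1-methyl-3-methylidene-4-oxocyclohexane-1-carboxylate, via ammonium iodide 11 (not isolated)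
Conditions: MeI, CH2Cl2, rt; then sat. aq. NaHCO3, rt
Reagents that add atoms: none
Why: N-Methylation makes the amine a leaving group and mild base triggers E1cB (Hofmann-type) elimination across C10–C20 to the α-methylene ketone, which is used at once to avoid migration of the double bond into the ring.

Step 7
Reactants: 12 tert-butyl 2-{[(tert-butyldiphenylsilyl)oxy]methyl}-1-methyl-3-methylidene-4-oxocyclohexane-1-carboxylate
Product: 13 3-{[(tert-butyldiphenylsilyl)oxy]methyl}-4-(hydroxymethyl)-4-methyl-2-methylidenecyclohexan-1-ol (O1, C6 and C19 on one face)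
Conditions: LiAlH4, Et2O, −78 °C → rt; aq. potassium sodium tartrate
Reagents that add atoms: none
Why: Hydride reduction: LiAlH4 adds 1,2 to the s-cis enone from the ring face opposite to C6 and C19 (axial attack on the chair with C6 equatorial, and the only open face of the other chair), giving the C1 alcohol cis to C6, and it reduces the tert-butyl ester to the C19 alcohol.

Step 8
Reactants: 13 allylic 1,19-diol
Product: 14 1,19-bis(triethylsilyl) ether of 13
Conditions: Et3SiCl, imidazole, DMAP (cat.), DMF, rt
Reagents that add atoms: chlorotriethylsilane, CC[Si](Cl)(CC)CC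
Why: Imidazole-promoted silylation gives ethers with no acidic hydrogen, which tolerate the lactone enolate chemistry of step 11.

Step 9
Reactants: 14 1,19-bis(triethylsilyl) ether
Product: 15 C10–C20 spiro-epoxide (both C10 epimers)
Conditions: mCPBA, NaHCO3, CH2Cl2, 0 °C
Reagents that add atoms: 3-chloroperbenzoic acid, OOC(=O)c1cccc(Cl)c1
Why: Prilezhaev epoxidation of the 1,1-disubstituted alkene; the C10 configuration need not be controlled because C10 becomes a planar radical in step 10.

Step 10
Reactants: 15 C10–C20 spiro-epoxide; 16 2,2,2-trifluoroethyl acrylate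
Product: 17 spiro-δ-lactone (C7 lactone, C8H2, C9H2; C9 trans and C20 cis to C6)
Conditions: Cp2TiCl2 (0.3 equiv), Zn dust, 2,4,6-collidine·HCl, 16 (5 equiv), THF, rt
Reagents that add atoms: none
Why: Nugent–RajanBabu reaction: Cp2TiCl (trivalent titanium, formed from Cp2TiCl2 and Zn) opens the epoxide to the tertiary C10 radical, which adds to the acrylate (Giese addition) from the face anti to the axial C19 substituent, and after reduction and protonation the titanium alkoxide on C20 lactonises onto the activated ester, which sets C10.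

Step 11
Reactants: 17 spiro-δ-lactone; 18 di-tert-butyl dicarbonate
Product: 19 C8 tert-butoxycarbonyl spiro-lactone (C8 epimers)
Conditions: LiN(i-Pr)2 (2.2 equiv), THF, −78 °C; then 18, −78 → −40 °C; AcOH
Reagents that add atoms: none
Why: Claisen-type C-acylation of the lactone lithium enolate installs C15; the second equivalent of base traps the malonate-type product and prevents double acylation.

Step 12
Reactants: 19 C8 tert-butoxycarbonyl spiro-lactone
Product: 20 1,19-diol
Conditions: HF·pyridine, pyridine, THF, 0 °C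
Reagents that add atoms: none
Why: Selective desilylation: fluoride cleaves the two triethylsilyl ethers far faster than the bulky tert-butyldiphenylsilyl ether.

Step 13
Reactants: 20 1,19-diol
Product: 21 1,19-diacetate
Conditions: Ac2O, pyridine, DMAP (0.1 equiv), CH2Cl2, 0 °C → rt
Reagents that add atoms: acetic anhydride, CC(=O)OC(C)=O
Why: DMAP-catalysed acetylation installs the final O1 and O19 acetates before the cycloaddition, so that a small acetoxy group and not a silyl ether flanks the C1 face of the dienophile.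

Step 14
Reactants: 21 1,19-diacetate
Product: 23 C8=C9 dienophile (tert-butyl 2-oxo-5,6-dihydro-2H-pyran-3-carboxylate spiro-fused to ring A at C10), via selenide 22 (not isolated)
Conditions: NaH (1.05 equiv), THF, 0 °C; PhSeCl; then 30 % H2O2, CH2Cl2, 0 °C → rt
Reagents that add atoms: none
Why: α-Selenenylation of the malonate-type sodium enolate (the only hydrogen acidic enough for NaH), then oxidation and selenoxide syn-elimination, which can only use a C9 hydrogen, gives the doubly activated dienophile.

Step 15
Reactants: 23 C8=C9 dienophile; 24 2-(trimethylsilyloxy)buta-1,3-diene; 25 acetaldehyde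
Product: 27 C12 ketone with C13 1-hydroxyethyl group (C13 and C16 epimers), via cycloadduct silyl enol ether 26 (not isolated)
Conditions: 24 (5 equiv), BHT (cat.), toluene, 110 °C, sealed tube; evaporate; then 25, BF3·OEt2, CH2Cl2, −78 °C; aq. NaHCO3
Reagents that add atoms: none
Why: Diels–Alder reaction with para regiochemistry (the CH2 next to the silyloxy carbon bonds to the electrophilic C9) and suprafacial, hence cis, fusion; the diene approaches the face flanked by C1–OAc and not the face carrying the bulkier C5–CH2OSi arm next to quaternary C4, which sets C8 and C9, and the regiodefined silyl enol ether then undergoes a Mukaiyama aldol reaction at C13 only.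

Step 16
Reactants: 27 C12 ketone with C13 1-hydroxyethyl group
Product: 28 C12 ketone with C13 acetyl group (β-diketone)
Conditions: Dess–Martin periodinane, pyridine, CH2Cl2, rt
Reagents that add atoms: none
Why: Periodinane oxidation of the secondary alcohol gives the β-diketone and erases the aldol stereocentres.

Step 17
Reactants: 28 β-diketone
Product: 29 C12 enol triflate (C12=C13) with C13 acetyl group
Conditions: Tf2O, Et3N, CH2Cl2, −78 °C
Reagents that add atoms: trifluoromethanesulfonic anhydride, FC(F)(F)S(=O)(=O)OS(=O)(=O)C(F)(F)F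
Why: O-Sulfonylation of the predominant endocyclic enol (C12–OH, C12=C13) gives the vinylogous acyl triflate and marks the ring oxygen for removal.

Step 18
Reactants: 29 C12 enol triflate
Product: 31 C13 methyl ketone (acetyl cis to the C15 ester), via enone 30 (not isolated)
Conditions: H2 (1 atm), 10 % Pd/C, NaHCO3, EtOAc, rt; filter; DBU (0.3 equiv), CH2Cl2, rt
Reagents that add atoms: none
Why: Hydrogenolysis of the electron-poor C12–OTf bond and hydrogenation of the resulting enone remove the C12 oxygen, and base equilibration through the C16 enol places the acetyl group equatorial and cis to C15, because the trans epimer would be 1,3-diaxial to C7 (thermodynamic control of C13).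

Step 19
Reactants: 31 C13 methyl ketone
Product: 32 N-(tert-butyldimethylsilyl)hydrazone of 31
Conditions: t-BuMe2SiNHNHSiMe2t-Bu, Sc(OTf)3 (1 mol %), CH2Cl2, rt
Reagents that add atoms: 1,2-bis(tert-butyldimethylsilyl)hydrazine, CC(C)(C)[Si](C)(C)NN[Si](C)(C)C(C)(C)C
Why: Lewis-acid-catalysed condensation of the methyl ketone with the bis-silyl hydrazine gives the N-silyl hydrazone under non-nucleophilic conditions that leave lactone and esters untouched.

Step 20
Reactants: 32 N-(tert-butyldimethylsilyl)hydrazone
Product: 33 C13 1-iodovinyl tert-butyl ester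
Conditions: I2 (2.5 equiv), 1,1,3,3-tetramethylguanidine, THF, 0 °C → rt
Reagents that add atoms: iodine, II
Why: Barton vinyl iodide synthesis: iodine oxidises the hydrazone to the diazo compound and then to an α-iodo cation, which loses a proton from the unhindered methyl group under guanidine base to give the 1-iodovinyl group.

Step 21
Reactants: 33 C13 1-iodovinyl tert-butyl ester
Product: 34 C15 carboxylic acid
Conditions: CF3CO2H/CH2Cl2 (1:4), 0 °C → rt
Reagents that add atoms: none
Why: Acidolysis of the tert-butyl ester (E1 loss of 2-methylpropene) frees the C15 acid, while acetates, lactone, alkenyl iodide and the tert-butyldiphenylsilyl ether are stable to this acid.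

Step 22
Reactants: 34 C15 carboxylic acid
Product: 36 C15 aldehyde with C13 1-iodovinyl group (key-step precursor), via acid chloride 35 (not isolated)
Conditions: (COCl)2, DMF (cat.), CH2Cl2, 0 °C → rt; evaporate; LiAlH(Ot-Bu)3 (1.1 equiv), THF, −78 °C
Reagents that add atoms: none
Why: Acid chloride formation (Vilsmeier-type activation) and partial reduction with the hindered alkoxyaluminium hydride stop at the aldehyde and spare lactone and acetates; C8 has no hydrogen, so neither a ketene nor epimerisation is possible.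

Step 23
Reactants: 36 C15 aldehyde with C13 1-iodovinyl group
Product: 37 C15 allylic alcohol with ring D closed (key-step product)
Conditions: CrCl2 (8 equiv), NiCl2 (2 mol %), degassed DMSO, rt, 0.005 M
Reagents that add atoms: none
Why: Zerovalent nickel, formed from NiCl2 by divalent chromium, inserts into the C16–I bond and passes the alkenyl group to chromium; the alkenylchromium species is nucleophilic but hardly basic and adds to the neopentyl C15 aldehyde (intramolecular Nozaki–Hiyama–Kishi reaction, closest type: Ni/Cr-mediated alkenyl halide–aldehyde coupling). Ring D closes in the 5-exo-trig mode (C16 attacks C15, the C=O lying outside the new ring), which requires the chair of ring C in which C15 and C16 are both axial; ring inversion can reach it because the two groups are 1,3-cis. The only new stereocentre, C15, is fixed by the orientation of the chromium-bound formyl oxygen in the bridged transition state, and either epimer serves because step 24 oxidises it. The step needs chemoselectivity for the aldehyde over the lactone, two acetates and the silyl ether, which the carbonyl selectivity of organochromium reagents secures, and the quaternary C8 excludes enolisation.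

Step 24
Reactants: 37 C15 allylic alcohol
Product: 38 C15 ketone (α-methylene cyclopentanone), O6 silyl ether
Conditions: Dess–Martin periodinane, pyridine, CH2Cl2, 0 °C → rt
Reagents that add atoms: none
Why: Dess–Martin oxidation of the allylic carbinol gives the enone and removes the uncontrolled C15 stereocentre.

Step 25
Reactants: 38 C15 ketone, O6 silyl ether
Product: 39 target CNP0105570.2
Conditions: HF·pyridine, pyridine, THF, 0 °C → rt
Reagents that add atoms: none
Why: Fluoride-mediated desilylation under buffered, non-basic conditions frees the C6 hydroxyl without acetyl migration or conjugate addition to the enone.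

**Compound list**

1 | methyl 2-hydroxyacetate (methyl glycolate) | COC(=O)CO | starting material
2 | methyl 2-[(tert-butyldiphenylsilyl)oxy]acetate | COC(=O)CO[Si](c1ccccc1)(c1ccccc1)C(C)(C)C | intermediate
3 | tert-butyl propanoate | CCC(=O)OC(C)(C)C | starting material
4 | tert-butyl 4-[(tert-butyldiphenylsilyl)oxy]-2-methyl-3-oxobutanoate (racemic) | CC(C(=O)OC(C)(C)C)C(=O)CO[Si](c1ccccc1)(c1ccccc1)C(C)(C)C | intermediate
5 | but-3-en-2-one | CC(=O)C=C | starting material
6 | tert-butyl (2R)-2-{[(tert-butyldiphenylsilyl)oxy]acetyl}-2-methyl-5-oxohexanoate | CC(=O)CC[C@@](C)(C(=O)OC(C)(C)C)C(=O)CO[Si](c1ccccc1)(c1ccccc1)C(C)(C)C | intermediate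
7 | tert-butyl (1R)-2-{[(tert-butyldiphenylsilyl)oxy]methyl}-1-methyl-4-oxocyclohex-2-ene-1-carboxylate (ring A enone: C1 ketone, C10=C5, quaternary C4) | O=C1CC[C@@](C)(C(=O)OC(C)(C)C)C(CO[Si](c2ccccc2)(c2ccccc2)C(C)(C)C)=C1 | intermediate
8 | N,N-dimethylmethyleneiminium iodide | C=[N+](C)C.[I-] | starting material
9 | diethoxy(methyl)silyl enol ether (O–Si on C1, C1=C10; H5 trans to the C4 ester; not isolated) | C1=C(O[Si](C)(OCC)OCC)CC[C@@](C)(C(=O)OC(C)(C)C)[C@H]1CO[Si](c1ccccc1)(c1ccccc1)C(C)(C)C | intermediate
10 | tert-butyl 3-[(dimethylamino)methyl]-2-{[(tert-butyldiphenylsilyl)oxy]methyl}-1-methyl-4-oxocyclohexane-1-carboxylate (silyloxymethyl arm cis to the ester; C10 epimers) | CN(C)CC1C(=O)CC[C@@](C)(C(=O)OC(C)(C)C)[C@H]1CO[Si](c1ccccc1)(c1ccccc1)C(C)(C)C | intermediate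
11 | trimethylammonium iodide of 10 (not isolated) | C[N+](C)(C)CC1C(=O)CC[C@@](C)(C(=O)OC(C)(C)C)[C@H]1CO[Si](c1ccccc1)(c1ccccc1)C(C)(C)C.[I-] | intermediate
12 | tert-butyl 2-{[(tert-butyldiphenylsilyl)oxy]methyl}-1-methyl-3-methylidene-4-oxocyclohexane-1-carboxylate (arm cis to the ester) | C=C1C(=O)CC[C@@](C)(C(=O)OC(C)(C)C)[C@H]1CO[Si](c1ccccc1)(c1ccccc1)C(C)(C)C | intermediate
13 | 3-{[(tert-butyldiphenylsilyl)oxy]methyl}-4-(hydroxymethyl)-4-methyl-2-methylidenecyclohexan-1-ol (O1, C6, C19 all cis) | C=C1[C@@H](O)CC[C@@](C)(CO)[C@H]1CO[Si](c1ccccc1)(c1ccccc1)C(C)(C)C | intermediate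
14 | 1,19-bis(triethylsilyl) ether of 13 | C=C1[C@@H](O[Si](CC)(CC)CC)CC[C@@](C)(CO[Si](CC)(CC)CC)[C@H]1CO[Si](c1ccccc1)(c1ccccc1)C(C)(C)C | intermediate
15 | C10–C20 spiro-epoxide of 14 (1-oxaspiro[2.5]octane; both C10 epimers) | C1OC12[C@@H](O[Si](CC)(CC)CC)CC[C@@](C)(CO[Si](CC)(CC)CC)[C@H]2CO[Si](c1ccccc1)(c1ccccc1)C(C)(C)C | intermediate
16 | 2,2,2-trifluoroethyl acrylate | C=CC(=O)OCC(F)(F)F | starting material
17 | spiro-δ-lactone (2-oxaspiro[5.5]undecan-3-one; C7(=O)–O–C20, C8H2, C9H2; O1 and O19 triethylsilyl, O6 tert-butyldiphenylsilyl; C9 trans to C6) | O=C1CC[C@]2(CO1)[C@@H](O[Si](CC)(CC)CC)CC[C@@](C)(CO[Si](CC)(CC)CC)[C@H]2CO[Si](c1ccccc1)(c1ccccc1)C(C)(C)C | intermediate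
18 | di-tert-butyl dicarbonate | CC(C)(C)OC(=O)OC(=O)OC(C)(C)C | starting material
19 | C8 tert-butoxycarbonyl derivative of 17 (C8 epimers) | CC(C)(C)OC(=O)C1C[C@]2(COC1=O)[C@@H](O[Si](CC)(CC)CC)CC[C@@](C)(CO[Si](CC)(CC)CC)[C@H]2CO[Si](c1ccccc1)(c1ccccc1)C(C)(C)C | intermediate
20 | 1,19-diol from 19 | CC(C)(C)OC(=O)C1C[C@]2(COC1=O)[C@@H](O)CC[C@@](C)(CO)[C@H]2CO[Si](c1ccccc1)(c1ccccc1)C(C)(C)C | intermediate
21 | 1,19-diacetate of 20 | CC(C)(C)OC(=O)C1C[C@]2(COC1=O)[C@@H](OC(C)=O)CC[C@@](C)(COC(C)=O)[C@H]2CO[Si](c1ccccc1)(c1ccccc1)C(C)(C)C | intermediate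
22 | C8 phenylselenide of 21 (not isolated) | CC(C)(C)OC(=O)C1([Se]c3ccccc3)C[C@]2(COC1=O)[C@@H](OC(C)=O)CC[C@@](C)(COC(C)=O)[C@H]2CO[Si](c1ccccc1)(c1ccccc1)C(C)(C)C | intermediate
23 | dienophile: tert-butyl 2-oxo-5,6-dihydro-2H-pyran-3-carboxylate spiro-fused at C10 to ring A (C8=C9) | CC(C)(C)OC(=O)C1=C[C@]2(COC1=O)[C@@H](OC(C)=O)CC[C@@](C)(COC(C)=O)[C@H]2CO[Si](c1ccccc1)(c1ccccc1)C(C)(C)C | intermediate
24 | 2-(trimethylsilyloxy)buta-1,3-diene | C=CC(=C)O[Si](C)(C)C | starting material
25 | acetaldehyde | CC=O | starting material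
26 | cycloadduct: ring C cis-fused to the lactone, C12 trimethylsilyl enol ether (C12=C13), C15 tert-butyl ester (not isolated) | CC(C)(C)OC(=O)[C@]23CC=C(O[Si](C)(C)C)C[C@H]2[C@]1(COC3=O)[C@@H](OC(C)=O)CC[C@@](C)(COC(C)=O)[C@H]1CO[Si](c1ccccc1)(c1ccccc1)C(C)(C)C | intermediate
27 | C12 ketone with C13 1-hydroxyethyl group (C13, C16 epimers) | CC(C)(C)OC(=O)[C@]23CC(C(C)O)C(=O)C[C@H]2[C@]1(COC3=O)[C@@H](OC(C)=O)CC[C@@](C)(COC(C)=O)[C@H]1CO[Si](c1ccccc1)(c1ccccc1)C(C)(C)C | intermediate
28 | C12 ketone with C13 acetyl group (β-diketone) | CC(C)(C)OC(=O)[C@]23CC(C(C)=O)C(=O)C[C@H]2[C@]1(COC3=O)[C@@H](OC(C)=O)CC[C@@](C)(COC(C)=O)[C@H]1CO[Si](c1ccccc1)(c1ccccc1)C(C)(C)C | intermediate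
29 | C12 enol triflate (C12=C13) with C13 acetyl group | CC(C)(C)OC(=O)[C@]23CC(C(C)=O)=C(OS(=O)(=O)C(F)(F)F)C[C@H]2[C@]1(COC3=O)[C@@H](OC(C)=O)CC[C@@](C)(COC(C)=O)[C@H]1CO[Si](c1ccccc1)(c1ccccc1)C(C)(C)C | intermediate
30 | C12=C13 enone with C13 acetyl group (not isolated) | CC(C)(C)OC(=O)[C@]23CC(C(C)=O)=CC[C@H]2[C@]1(COC3=O)[C@@H](OC(C)=O)CC[C@@](C)(COC(C)=O)[C@H]1CO[Si](c1ccccc1)(c1ccccc1)C(C)(C)C | intermediate
31 | C13 methyl ketone (acetyl cis to the C15 tert-butyl ester) | CC(C)(C)OC(=O)[C@]23C[C@H](C(C)=O)CC[C@H]2[C@]1(COC3=O)[C@@H](OC(C)=O)CC[C@@](C)(COC(C)=O)[C@H]1CO[Si](c1ccccc1)(c1ccccc1)C(C)(C)C | intermediate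
32 | N-(tert-butyldimethylsilyl)hydrazone of 31 | CC(C)(C)OC(=O)[C@]23C[C@H](C(C)=NN[Si](C)(C)C(C)(C)C)CC[C@H]2[C@]1(COC3=O)[C@@H](OC(C)=O)CC[C@@](C)(COC(C)=O)[C@H]1CO[Si](c1ccccc1)(c1ccccc1)C(C)(C)C | intermediate
33 | C13 1-iodovinyl compound, C15 tert-butyl ester | CC(C)(C)OC(=O)[C@]23C[C@H](C(I)=C)CC[C@H]2[C@]1(COC3=O)[C@@H](OC(C)=O)CC[C@@](C)(COC(C)=O)[C@H]1CO[Si](c1ccccc1)(c1ccccc1)C(C)(C)C | intermediate
34 | C15 carboxylic acid | OC(=O)[C@]23C[C@H](C(I)=C)CC[C@H]2[C@]1(COC3=O)[C@@H](OC(C)=O)CC[C@@](C)(COC(C)=O)[C@H]1CO[Si](c1ccccc1)(c1ccccc1)C(C)(C)C | intermediate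
35 | C15 acid chloride (not isolated) | ClC(=O)[C@]23C[C@H](C(I)=C)CC[C@H]2[C@]1(COC3=O)[C@@H](OC(C)=O)CC[C@@](C)(COC(C)=O)[C@H]1CO[Si](c1ccccc1)(c1ccccc1)C(C)(C)C | intermediate
36 | key-step precursor: C8 formyl, C13 1-iodovinyl (1,3-cis), 1,19-diacetate, O6 tert-butyldiphenylsilyl ether | O=C[C@]23C[C@H](C(I)=C)CC[C@H]2[C@]1(COC3=O)[C@@H](OC(C)=O)CC[C@@](C)(COC(C)=O)[C@H]1CO[Si](c1ccccc1)(c1ccccc1)C(C)(C)C | intermediate
37 | key-step product: C15 allylic alcohol, ring D closed, C16=C17 exocyclic (C15 as drawn; its epimer serves equally) | C=C1[C@@H](O)[C@]23C[C@H]1CC[C@H]2[C@]1(COC3=O)[C@@H](OC(C)=O)CC[C@@](C)(COC(C)=O)[C@H]1CO[Si](c1ccccc1)(c1ccccc1)C(C)(C)C | intermediate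
38 | C15 ketone (α-methylene cyclopentanone), O6 tert-butyldiphenylsilyl ether | C=C1C(=O)[C@]23C[C@H]1CC[C@H]2[C@]1(COC3=O)[C@@H](OC(C)=O)CC[C@@](C)(COC(C)=O)[C@H]1CO[Si](c1ccccc1)(c1ccccc1)C(C)(C)C | intermediate
39 | CNP0105570.2 | C=C1C(=O)[C@]23C[C@H]1CC[C@H]2[C@]1(COC3=O)[C@@H](OC(C)=O)CC[C@@](C)(COC(C)=O)[C@H]1CO | target

Total step count: 25. Longest linear sequence: 25 steps (1 → 39).

**Steps most likely to fail**

1. Step 23 (key step). Ring C must invert to the chair that places C15 and C16 axial, and this chair also forces the spiro carbon C10 axial. If inversion is slow, the alkenylchromium species may be protonated (loss of iodine without ring closure), or the aldehyde may be reduced by excess divalent chromium. Fallback: the route sets out from methyl ketone 31 and returns at enone 38, forming the same C15–C16 bond by ketyl coupling. Acidolysis of 31 (CF3CO2H) gives the keto acid F1. Acid chloride formation and reduction with LiAlH(Ot-Bu)3 at −78 °C give the keto aldehyde F2. SmI2 (divalent samarium) in THF at −78 °C effects an intramolecular pinacol coupling of the C15 aldehyde with the C16 ketone and closes ring D as the C15,C16-diol F3. Parikh–Doering oxidation of the secondary C15 hydroxyl gives the ketol F4. Dehydration of the tertiary C16 hydroxyl with Burgess reagent can place the double bond only at C16=C17, because C13 is a bridgehead, and gives 38.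

2. Step 15. The diene may discriminate poorly between the two faces of the C8=C9 bond, since both are flanked by ring A carbons, or the cycloaddition at the neopentyl C9 may be slow enough for the diene to oligomerise. Fallback: the route sets out from dienophile 23 and returns at 27, replacing substrate control by catalyst control in a stepwise annulation. Cu(OTf)2 with (S,S)-2,2'-isopropylidenebis(4-tert-butyl-2-oxazoline) (10 mol %, CH2Cl2, −40 °C; antipode chosen to shield the C5 face) chelates the lactone and ester carbonyls of 23. Diene 24 then adds at C9 in a Mukaiyama–Michael step, and the resulting silyl ketene acetal closes onto the liberated enone by intramolecular Michael addition. The same silyl enol ether 26 results and is taken through the aldol reaction as before.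

3. Step 20. Proton loss from the α-iodo cation may not be regioselective (giving the internal iodoalkene C13=C16), or the cation may be trapped as the geminal diiodide. Fallback: the route sets out from methyl ketone 31 and returns at 33. Kinetic deprotonation of the methyl group with KN(SiMe3)2 in the presence of PhNTf2 (THF, −78 °C) gives the terminal enol triflate F5. Nickel-catalysed triflate–iodide exchange (Ni(OAc)2·4H2O, 1,5-cyclooctadiene, NaI, DMA/THF, rt) then gives 33.

**Further compounds**

F1 | step 23 | C15 carboxylic acid with C13 acetyl group | OC(=O)[C@]23C[C@H](C(C)=O)CC[C@H]2[C@]1(COC3=O)[C@@H](OC(C)=O)CC[C@@](C)(COC(C)=O)[C@H]1CO[Si](c1ccccc1)(c1ccccc1)C(C)(C)C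
F2 | step 23 | C15 aldehyde with C13 acetyl group (keto aldehyde) | O=C[C@]23C[C@H](C(C)=O)CC[C@H]2[C@]1(COC3=O)[C@@H](OC(C)=O)CC[C@@](C)(COC(C)=O)[C@H]1CO[Si](c1ccccc1)(c1ccccc1)C(C)(C)C
F3 | step 23 | ring D C15,C16-diol with C16 methyl group (C15, C16 epimers) | CC1(O)C(O)[C@]23C[C@H]1CC[C@H]2[C@]1(COC3=O)[C@@H](OC(C)=O)CC[C@@](C)(COC(C)=O)[C@H]1CO[Si](c1ccccc1)(c1ccccc1)C(C)(C)C
F4 | step 23 | C15 ketone with tertiary C16 hydroxyl and C16 methyl group (ketol) | CC1(O)C(=O)[C@]23C[C@H]1CC[C@H]2[C@]1(COC3=O)[C@@H](OC(C)=O)CC[C@@](C)(COC(C)=O)[C@H]1CO[Si](c1ccccc1)(c1ccccc1)C(C)(C)C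
F0 | step 15 | none | none
F5 | step 20 | C13 1-(trifluoromethanesulfonyloxy)vinyl compound, C15 tert-butyl ester | CC(C)(C)OC(=O)[C@]23C[C@H](C(OS(=O)(=O)C(F)(F)F)=C)CC[C@H]2[C@]1(COC3=O)[C@@H](OC(C)=O)CC[C@@](C)(COC(C)=O)[C@H]1CO[Si](c1ccccc1)(c1ccccc1)C(C)(C)C
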